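The rate constants come from no measurement; the result is computed.

Looking towards late times, the scheme gives the catalyst one exit, the capture of catalyst intermediate B (from here on B, and likewise A and C) to trapped intermediate, and no way back, so I asked how quickly live catalyst is lost.

    catalyst intermediate B → catalyst intermediate C (k1 = 180 h⁻¹)
    reagent + free catalyst → catalyst intermediate A (k2 = 5300 M⁻¹ h⁻¹)
    substrate + catalyst intermediate A ⇌ catalyst intermediate B (K3 = 94 M⁻¹, k3 = 21000 M⁻¹ h⁻¹)
    catalyst intermediate B + capture agent → trapped intermediate (k4 = 2900 M⁻¹ h⁻¹)
    catalyst intermediate C → free catalyst + target (k5 = 62 h⁻¹)
    2 substrate → self-condensation product (k6 = 17 M⁻¹ h⁻¹)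

substrate 14 mM; reagent 35.0 mM; capture agent 4.20 mM; free catalyst 70 µM

* apparent order in free catalyst when 30 % of the substrate are converted (percent change of the rate of making target for one percent more free catalyst charged)

I took the round as steady, with [substrate] midway to the conversion asked about, which I call the mark, at 11.9 mM, and [reagent] and [capture agent] as charged, and counted each form against B:

| Form | Held per unit of B |
|---|---|
| B | 1 |
| C | 2.90 |
| free catalyst | 0.970 |
| A | 1.66 |

Row C stands highest: C releases target at 62 h⁻¹, slower than B forms C at 180 h⁻¹. Row A comes next, and it is the row that moves with [substrate]. The free catalyst row stands lowest, with the reagent taking up free catalyst at 190 h⁻¹.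

Row B is the one I carried forward: in the scheme, capture touches that form and no other. Capture takes B at 12 h⁻¹, and B is one part in the sum of the column. Dividing gives 1.86 h⁻¹, the death rate of live catalyst, a pseudo-first-order loss. Integrated, live catalyst falls exponentially with time.

Self-condensation without any catalysis, integrated as a second-order loss, reaches the mark in 0.900 h. On this reckoning, 18.7 % of the catalyst is still live at that time. I expected a larger charge of catalyst to reach the mark sooner and to have a larger surviving fraction there, and so an order above one, but I stopped without a figure.

The forecast gave 1.29, on the ground that “More catalyst reaches 30 % conversion sooner, with less decay”.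

The flask gives 1.3, with the mark reached at 0.732 h.

The largest single effect on this order is the trapping step: with that step taken away from the same flask, the order is 1.0. The death rate predicts 42.8 % of the catalyst trapped at 0.300 h, and the flask holds 43.2 %. Carried to 0.732 h, it predicts a factor of 3.90 between keeping all the catalyst live and losing it at this rate, and the flask without the trapping step makes target at the mark at 3.74 times the actual rate.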